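(The rate constants are invented.)

In a one-step world, where substrate meets substrate and makes homo dimer, a flask has one time constant and a run has one length, and their ratio tells us how far it gets. Our flask has more steps than that, so here it is in full.

substrate 0.27 M; scavenger 0.216 M; gas 160 mM (held); initiator 1.4 mM; time 8.0 min

    reagent + released group ⇌ idle adduct, settled at all times (K1 = 7.8 L mol⁻¹)
    reagent + first chain carrier ⇌ target + second chain carrier (K2 = 3.8, k2 = 7.5 × 10⁵ L mol⁻¹ s⁻¹)
    substrate + initiating radical → capped initiator + first chain carrier (k3 = 1.6 × 10⁶ L mol⁻¹ s⁻¹)
    scavenger + released group → scavenged by-product (k4 = 85 L mol⁻¹ s⁻¹)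
    gas ⇌ reagent, rate k5*(csat - [reagent]) (k5 = 0.58 s⁻¹, csat = 160 mM)
    2 substrate → homo dimer (k6 = 0.033 L mol⁻¹ s⁻¹)
    initiator → 2 initiating radical (k7 = 0.15 s⁻¹)
    substrate + second chain carrier → released group + first chain carrier (k8 = 62000 L mol⁻¹ s⁻¹)
    2 second chain carrier → ended chains (k9 = 4 × 10⁸ L mol⁻¹ s⁻¹)

- percentages count the substrate that a species holds: one homo dimer counts as two
- released group is meant together with its idle adduct
- a doubled species enters its step squared and goes two at a time
- at the start none of reagent is dissolved
- run time (flask): 8.0 min

1. part of the substrate that has reacted at 8.0 min
2. share of the unused reagent that is free and not bound as idle adduct, at 8.0 min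

We start with the step 2 substrate → homo dimer (k6 = 0.033 L mol⁻¹ s⁻¹). Its first half-life at the charge, for substrate by this step alone, is 0.935 min, and the run lasts 8.0 min. We call the run time counted in these half-lives the dimer number, 8.55. In the one-step world the fraction of the charge left is one over one plus this number, so 89.5% has reacted.

Now we go round once more. The chain also eats substrate, but the initiator has a half-life of 0.077 min, shorter than 0.935 min, so we treat the chain as a burst at the start. While it lasts, second chain carrier sits at the level where its making from initiator balances its ending in pairs, and substrate falls pseudo-first-order. Summed over the life of the initiator, this gives a depth 0.599. The burst turns the one in our formula into 1.82, which is less than the dimer number. We commit to 90.4% reacted. Our reckoning stops short of the free share of reagent.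

The forecast says 90.6% (range 88.5% to 92.5%), where we have 90.4%, and 100% free (range 99.9% to 100%), since the “scavenger is in excess of all the released group formed”.

The flask gives 90.5% reacted and 100% free. At 8.00 min it holds 8.75 × 10⁻¹⁰ M of idle adduct against 0.160 M of reagent. Now take the neighbour flask charged with 0.68 M of substrate, its initiator charge held, so the burst term stays 1.82. Its dimer number is 21.5, which puts 4.29% of its charge left, and that neighbour flask ends with 4.20% of its substrate.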